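## The problem

Target 16 is two benzene rings held together by a single ether oxygen. Ring A carries a carboxyl group at C1, a free hydroxyl at C2, the ether oxygen at C4 and a heptyl chain at C6. Ring B carries a carboxyl group at C1', the ether oxygen at C2', a methoxy group at C4' and a heptyl chain at C6'. There is no stereocentre, so the problem is one of position, crowding and functional-group survival.

Both rings are the same 6-heptyl-2,4-dioxygenated benzoic acid. Their oxygens must nevertheless end in three different states: free OH on C2, methyl ether on C4', diaryl ether between C4 and C2'. The ether bond is the hard bond. At C2' it stands beside a carboxyl group that is itself hemmed in by the heptyl chain, in an electron-rich ring, and at C4 only one para carboxyl group offers activation.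

Both acids are of the resorcylic type. They lose CO2 when heated in acid, their doubly ortho-substituted esters resist saponification, and the methyl ether rules out strong Lewis acids, so the last unmasking must be neutral.

The enabling feature is this: the ether oxygen, C2', C1', the carboxyl carbon on C1', one of its oxygens and C4 of ring A can be closed to a six-membered ring, and C4 lies para to the carboxyl carbon on C1, which can take up negative charge. Compound 16 is therefore one of the two ways of opening a spiro adduct at C4. The other way gives a depside, the ester of the ring B acid with O-4 of ring A, and esters are easy to make.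

## Retrosynthesis

**16 to 15.** The O–CH2 bond of a benzyl ester on the ring A carboxyl is cut. Only this acid needs a mask, because the ring B acid is set free by the key step itself. A benzyl ester is preferred to a methyl ester, since a doubly ortho-substituted ester would need hard saponification, whereas hydrogenolysis is neutral and cold. The forward reaction must only leave the diaryl ether and both acids untouched.

**15 to 13, through 14.**
- The ether is cut on its ring A side (O–C4), not on its ring B side (O–C2').
- C2' sits in the more electron-rich ring, between H and a crowded carboxyl, and would need a halide placed there on purpose.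
- C4 is para to an acceptor and already bears an oxygen in every simple precursor.
- Joining C4 again to a carboxyl oxygen of ring B gives the depside phenoxide 13, an isomer of the salt of 15 in which the hindered ether has become an ordinary ester.
- The forward reaction is an O-to-O Smiles rearrangement through the spiro adduct 14. It must run with one ester as the only activating group.

**13 to 12 + 9.** The acyl C–O bond of the depside is cut. The acyl part is written as the salicylate acetonide 9, not as a free acid, because 9 is at once protected, activated and the carrier of a latent O-2' phenoxide that appears only when the acyl group has been handed over. Compound 13 then need not be isolated, and the precursors of the key step are two single-ring compounds of half the size. The forward reaction asks that only the 4-OH of 12 is acylated and that 9 is the only acyl donor present.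

**9 to 8.** The O–CH3 bond is cut. In 8 the acetonide ties up the carboxyl group and the ortho oxygen, so the 7-OH is the only free position and methylation needs no selectivity.

**8 to 7, and 12 to 11 to 10 to 7.**
- In each ring the bond between the carboxyl-bearing carbon and the heptyl-bearing carbon is cut (aldol retron). Both rings unfold to the same acyclic chain, the diketo-dioxinone 7.
- Cutting the heptyl–arene bond or the arene–carboxyl bond would instead need a prefunctionalized arene for each ring and would leave the oxygen differentiation unsolved.
- The choice of base at room temperature or heat with benzyl alcohol decides whether the dioxinone is kept (8) or traded through acylketene 10 and triketo ester 11 for the benzyl ester (12).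

**7 to 4 + 5 (through 6), and 4 to 1 + 2 (through 3).** Two C–C bonds next to ketone carbonyls are cut (Claisen retrons). They lead to the commercial dioxinone 1, acetyl chloride 2 and the octanoic amide 5. The forward reactions ask for γ-selective and then terminal-selective C-acylation of the dienolate 3 and the dianion 6.

## Roads not taken

**Alternative 1:** cut the ether on its ring B side, O–C2'. This is the most obvious plan.
- Forward key step: Ullmann-type coupling of phenol 12 with benzyl 2-bromo-6-heptyl-4-methoxybenzoate A1 (CuI, amino acid ligand, Cs2CO3, dioxane, about 100 °C) to the dibenzyl ester A2, then hydrogenolysis.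
- A1 cannot come from 7. It needs a ring synthesis of its own that places bromine between H and the ester against the directing effect of the methoxy group.
- Its C–Br bond lies in an electron-rich ring beside a bulky ester, so insertion of copper is slow and reductive loss of halogen competes.
- The chelating salicylate unit of 12 binds copper and would call for a further protecting group.
- The chosen plan needs no halide and no metal, and it takes both rings from one precursor.

**Alternative 2:** cut O–C4 with ring A at the dihydro level and aromatize late.
- Forward key steps: a Michael–Dieckmann annulation gives the 1,3-dione A3. This is turned into its vinylogous acid chloride A4, which takes up the phenoxide of A5 by addition–elimination to give the enol ether A6. Dehydrogenation then gives A2.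
- The C–O bond forms easily, but A3 has two unlike carbonyl groups (C2 and C4), and only a modest steric difference decides which one is activated. An error here gives a positional isomer of the ether.
- The nucleophile is the chelated, hindered 2'-OH, and activation plus dehydrogenation add two steps.
- In the chosen plan the position of the ether is fixed by the ester tether and no change of oxidation level is needed.

**Alternative 3:** cut O–C2' and C1'–carboxyl together.
- Forward key step: fluoride releases the aryne A8 from the silyl triflate A7. The phenoxide of 12 adds to C2', and the aryl anion at C1' is carboxylated with CO2 in a three-component union.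
- The groups beside the triple bond do not secure the sense of addition. C1' has the heptyl chain next to it and C2' only hydrogen, which gives a weak steric bias toward C2' and almost no distortion of the aryne.
- The methoxy group is meta to C2' and para to C1', so its inductive pull favours the anion at C2' and hence attack at C1', the wrong way.
- The anion would have to be carboxylated beside the heptyl chain faster than it is protonated by the 2-OH of 12, and A7 itself needs several steps.
- The chosen plan reaches the same two neighbouring substituents with their positions fixed.

Key step: step 6

Remark on the chemistry: the target has no stereogenic element, so no step has to set configuration. Amide 5 is taken to be a catalogue compound.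

## Steps

**Step 1**
Reactants: 1 2,2,6-trimethyl-4H-1,3-dioxin-4-one; 2 acetyl chloride
Product: 4 2,2-dimethyl-6-(2-oxopropyl)-4H-1,3-dioxin-4-one, via lithium dienolate 3 (not isolated)
Conditions: LiN(SiMe3)2, THF, −78 °C; 2 (0.5 equiv), −78 °C; 1 M HCl
Reagents that add atoms: none
Why: Deprotonation of the 6-methyl group gives the dienolate 3, which is C-acylated at its exocyclic γ-carbon (vinylogous Claisen-type acylation). The acid chloride is the limiting reagent because 4 is more acidic than 1 and consumes a second equivalent of 3.

**Step 2**
Reactants: 4 2,2-dimethyl-6-(2-oxopropyl)-4H-1,3-dioxin-4-one; 5 N-methoxy-N-methyloctanamide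
Product: 7 6-(2,4-dioxoundecyl)-2,2-dimethyl-4H-1,3-dioxin-4-one, via dilithium dianion 6 (not isolated)
Conditions: LiN(i-Pr)2 (2.2 equiv), THF, −78 °C; 5, −78 → −40 °C; 1 M HCl
Reagents that add atoms: none
Why: In the dianion 6 the carbanion formed last, at the terminal CH2, is the most nucleophilic site, as in all 1,3-dicarbonyl dianions, and it attacks the amide (Claisen-type acylation). An N-methoxy-N-methyl amide releases the ketone only on work-up, so neither over-addition nor quenching by the acidic product occurs.

**Step 3**
Reactants: 7 6-(2,4-dioxoundecyl)-2,2-dimethyl-4H-1,3-dioxin-4-one
Product: 8 5-heptyl-7-hydroxy-2,2-dimethyl-4H-1,3-benzodioxin-4-one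
Conditions: Et3N, CH2Cl2, rt
Reagents that add atoms: none
Why: The amine enolizes the chain, and C5 of the dioxinone adds to the heptyl ketone in a 6-(enolexo)-exo-trig aldol closure. Loss of water and enolization of the remaining ketone give the arene (biomimetic polyketide aldol aromatization). At room temperature the dioxinone does not fragment, so the acetonide survives and only the 7-OH is free.

**Step 4**
Reactants: 8 5-heptyl-7-hydroxy-2,2-dimethyl-4H-1,3-benzodioxin-4-one
Product: 9 5-heptyl-7-methoxy-2,2-dimethyl-4H-1,3-benzodioxin-4-one
Conditions: MeI, K2CO3, acetone, reflux
Reagents that add atoms: iodomethane, CI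
Why: Williamson ether synthesis on the only free hydroxyl group. The acetonide is stable to carbonate in acetone.

**Step 5**
Reactants: 7 6-(2,4-dioxoundecyl)-2,2-dimethyl-4H-1,3-dioxin-4-one
Product: 12 benzyl 6-heptyl-2,4-dihydroxybenzoate, via acylketene 10 (not isolated), via benzyl triketo ester 11 (not isolated)
Conditions: BnOH (1.5 equiv), PhMe, 110 °C; then Cs2CO3, i-PrOH–CH2Cl2, rt; then 1 M HCl
Reagents that add atoms: benzyl alcohol, OCc1ccccc1
Why: At 110 °C the dioxinone loses acetone by a retro-hetero-Diels–Alder reaction, and the acylketene 10 is trapped by benzyl alcohol to give 11. Base then closes C2 of 11 onto the C7 ketone (aldol), and acid completes dehydration to the resorcylate (ketene trapping followed by aldol aromatization).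

**Step 6**
Reactants: 12 benzyl 6-heptyl-2,4-dihydroxybenzoate; 9 5-heptyl-7-methoxy-2,2-dimethyl-4H-1,3-benzodioxin-4-one
Product: 15 2-{4-[(benzyloxy)carbonyl]-3-heptyl-5-hydroxyphenoxy}-6-heptyl-4-methoxybenzoic acid, via depside phenoxide 13 (not isolated), via spiro adduct 14 (not isolated)
Conditions: 12, KN(SiMe3)2 (1.0 equiv), THF, 0 °C, then evaporation; 9 (1.1 equiv), DMSO, 4 Å MS, 60 → 110 °C, N2 sweep; cold 1 M HCl
Reagents that add atoms: none
Why: Proposed new method: each half of the relay belongs to a known reaction type, the opening of a salicylate acetonide (2,2-dimethyl-1,3-benzodioxin-4-one) by an oxygen nucleophile with loss of acetone and the O-to-O Smiles rearrangement of aryl salicylates and depsides to 2-aryloxybenzoic acids, but their union into one operation that makes a diaryl ether from a phenol and an acetonide is new. One equivalent of base deprotonates only the non-chelated, more acidic 4-OH of 12; this phenoxide adds to the lactone carbonyl of 9, whose ester is locked in the reactive s-cis geometry and is approached from above the ring plane, so that the neighbouring heptyl chain shields it less than it would an open ester, and collapse with loss of acetone uncovers O-2' as the phenoxide 13. O-2' then attacks C4 of ring A, which is para to the benzyl ester carbonyl that the hydrogen bond from the 2-OH holds in the ring plane, in a 6-exo-trig closure to the spiro adduct 14, whose new ring is again a 1,3-benzodioxin-4-one and so of a type that tolerates a heptyl chain beside its carbonyl. Adduct 14 opens by expelling the carboxylate oxygen, so the ring closed here does not survive, the ether oxygen of 15 is the former O-2' of 9, and the former phenol oxygen of 12 ends in the carboxyl group on C1'. Positional selectivity is built in: 9 is the only good acyl donor present (the benzyl ester of 12 is an open, chelated ester with a poor leaving group), O-2' is the only nucleophile that can reach an activated ring carbon through a six-membered transition state, and C4 is the only such carbon that bears a leaving group. All acyl transfers before 14 are reversible, whereas the two irreversible events, escape of acetone in the gas stream and formation of a carboxylate that is a far weaker base than any phenoxide present, both lie on the productive path. Keeping the system at the monoanion level matters, because the tautomer deprotonated at the 2-OH of ring A is unreactive but equilibrates with 13, whereas a dianion would switch ring A off. No stereocentre is formed.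

**Step 7**
Reactants: 15 2-{4-[(benzyloxy)carbonyl]-3-heptyl-5-hydroxyphenoxy}-6-heptyl-4-methoxybenzoic acid
Product: 16 4-(2-carboxy-3-heptyl-5-methoxyphenoxy)-6-heptyl-2-hydroxybenzoic acid
Conditions: H2 (1 atm), Pd/C, EtOAc, rt
Reagents that add atoms: none
Why: Hydrogenolysis of the benzyl ester is neutral and cold, so neither resorcylic acid loses CO2. The diaryl ether, the methyl ether and the chains are inert.

## Compound list

1 | 2,2,6-trimethyl-4H-1,3-dioxin-4-one | CC1=CC(=O)OC(C)(C)O1 | starting material
2 | acetyl chloride | CC(=O)Cl | starting material
3 | lithium 2,2-dimethyl-6-methylidene-1,3-dioxin-4-olate (dienolate of 1) | C=C1C=C([O-])OC(C)(C)O1.[Li+] | intermediate (not isolated)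
4 | 2,2-dimethyl-6-(2-oxopropyl)-4H-1,3-dioxin-4-one | CC(=O)CC1=CC(=O)OC(C)(C)O1 | intermediate
5 | N-methoxy-N-methyloctanamide | CCCCCCCC(=O)N(C)OC | starting material
6 | dilithium dianion of 4 (enolate at the ketone, dienolate at the dioxinone) | C=C([O-])C=C1C=C([O-])OC(C)(C)O1.[Li+].[Li+] | intermediate (not isolated)
7 | 6-(2,4-dioxoundecyl)-2,2-dimethyl-4H-1,3-dioxin-4-one | CCCCCCCC(=O)CC(=O)CC1=CC(=O)OC(C)(C)O1 | intermediate
8 | 5-heptyl-7-hydroxy-2,2-dimethyl-4H-1,3-benzodioxin-4-one | CCCCCCCc1cc(O)cc2OC(C)(C)OC(=O)c12 | intermediate
9 | 5-heptyl-7-methoxy-2,2-dimethyl-4H-1,3-benzodioxin-4-one | CCCCCCCc1cc(OC)cc2OC(C)(C)OC(=O)c12 | intermediate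
10 | 3,5,7-trioxotetradec-1-en-1-one (acylketene) | CCCCCCCC(=O)CC(=O)CC(=O)C=C=O | intermediate (not isolated)
11 | benzyl 3,5,7-trioxotetradecanoate | CCCCCCCC(=O)CC(=O)CC(=O)CC(=O)OCc1ccccc1 | intermediate (not isolated)
12 | benzyl 6-heptyl-2,4-dihydroxybenzoate | CCCCCCCc1cc(O)cc(O)c1C(=O)OCc1ccccc1 | intermediate
13 | potassium 2-({4-[(benzyloxy)carbonyl]-3-heptyl-5-hydroxyphenoxy}carbonyl)-3-heptyl-5-methoxyphenolate (depside phenoxide) | CCCCCCCc1cc(OC(=O)c2c([O-])cc(OC)cc2CCCCCCC)cc(O)c1C(=O)OCc1ccccc1.[K+] | intermediate (not isolated)
14 | potassium salt of the spiro adduct: 5-heptyl-7-methoxy-1,3-benzodioxin-4-one whose C2 is C4 of ring A, ring A being a cyclohexa-2,5-diene with heptyl, hydroxyl and an exocyclic benzyl ester enolate | O=C1OC2(C=C(O)C(=C([O-])OCc3ccccc3)C(CCCCCCC)=C2)Oc2cc(OC)cc(CCCCCCC)c12.[K+] | intermediate (not isolated)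
15 | 2-{4-[(benzyloxy)carbonyl]-3-heptyl-5-hydroxyphenoxy}-6-heptyl-4-methoxybenzoic acid | CCCCCCCc1cc(Oc2cc(OC)cc(CCCCCCC)c2C(=O)O)cc(O)c1C(=O)OCc1ccccc1 | intermediate
16 | 4-(2-carboxy-3-heptyl-5-methoxyphenoxy)-6-heptyl-2-hydroxybenzoic acid | CCCCCCCc1cc(Oc2cc(OC)cc(CCCCCCC)c2C(=O)O)cc(O)c1C(=O)O | target

## Step count and least certain steps

Total step count: 7. Longest linear sequence: 6 (steps 1, 2, 3, 4, 6, 7). Step 5 is a one-step branch from 7.

**Step 6 (key step, proposed new method).**
- The most likely failure is a stalled acyl transfer. The phenoxide of 12 is stabilized by its para ester and may leave the tetrahedral adduct faster than acetone is lost.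
- Next in likelihood is a slow ipso attack, since ring A is activated by one ester only.
- At the temperature then needed, several things may intervene: transfer of the benzyl group from the ester to a phenoxide, cleavage of the depside by traces of water, or loss of CO2 from the product carboxylate.
- The fallback uses known chemistry. It sets out from 9 and 12, comes back at 15, and separates the two events. Saponification of 9 (KOH, DMSO–H2O, 60 °C, cold acidification) gives 6-heptyl-2-hydroxy-4-methoxybenzoic acid F1. F1 and 12 are condensed through the mixed anhydride with (CF3CO)2O in toluene at room temperature. This is the classical depside condensation under acidic conditions, which acylates only the non-chelated 4-OH. It gives benzyl 6-heptyl-4-[(6-heptyl-2-hydroxy-4-methoxybenzoyl)oxy]-2-hydroxybenzoate F2, which is isolated and purified. F2 alone is then rearranged with K2CO3 in dry DMSO (Smiles rearrangement of a depside) to 15.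

**Step 2.**
- The most likely failure is proton transfer in place of acylation. The dianion 6 is a strong base, amide 5 has α-hydrogens, and the attack on an amide is slow at the low temperature that the dioxinone ring demands. Quenching of 6 and decay on warming may therefore outrun bond formation.
- The fallback sets out from 4 and comes back at 7 by aldol addition and oxidation. The dianion 6 is treated at −78 °C with octanal, a much better electrophile, to give racemic 6-(4-hydroxy-2-oxoundecyl)-2,2-dimethyl-4H-1,3-dioxin-4-one F3. Dess–Martin periodinane in CH2Cl2 then gives 7 and erases the stereocentre.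

**Step 5.**
- The most likely failure is capture of the ketene by an enol oxygen of its own chain (lactonization) in place of benzyl alcohol. Ring closure of 11 in the Claisen sense instead of the aldol sense under base is a second risk.
- The fallback sets out from 8 and comes back at 12. Saponification of the acetonide (KOH, DMSO–H2O, 80 °C, cold acidification) gives 6-heptyl-2,4-dihydroxybenzoic acid F4. Its carboxylate alone is alkylated by benzyl bromide with KHCO3 in DMF at room temperature to give 12.

## Further compounds

F1 | step 6 | 6-heptyl-2-hydroxy-4-methoxybenzoic acid | CCCCCCCc1cc(OC)cc(O)c1C(=O)O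
F2 | step 6 | benzyl 6-heptyl-4-[(6-heptyl-2-hydroxy-4-methoxybenzoyl)oxy]-2-hydroxybenzoate | CCCCCCCc1cc(OC(=O)c2c(O)cc(OC)cc2CCCCCCC)cc(O)c1C(=O)OCc1ccccc1
F3 | step 2 | 6-(4-hydroxy-2-oxoundecyl)-2,2-dimethyl-4H-1,3-dioxin-4-one (racemic) | CCCCCCCC(O)CC(=O)CC1=CC(=O)OC(C)(C)O1
F4 | step 5 | 6-heptyl-2,4-dihydroxybenzoic acid | CCCCCCCc1cc(O)cc(O)c1C(=O)O
A1 | alternative 1 | benzyl 2-bromo-6-heptyl-4-methoxybenzoate | CCCCCCCc1cc(OC)cc(Br)c1C(=O)OCc1ccccc1
A2 | alternative 1 | benzyl 4-{2-[(benzyloxy)carbonyl]-3-heptyl-5-methoxyphenoxy}-6-heptyl-2-hydroxybenzoate | CCCCCCCc1cc(Oc2cc(OC)cc(CCCCCCC)c2C(=O)OCc2ccccc2)cc(O)c1C(=O)OCc1ccccc1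
A3 | alternative 2 | benzyl 6-heptyl-2,4-dioxocyclohexane-1-carboxylate (racemic, mixture of diastereomers) | CCCCCCCC1CC(=O)CC(=O)C1C(=O)OCc1ccccc1
A4 | alternative 2 | benzyl 4-chloro-6-heptyl-2-oxocyclohex-3-ene-1-carboxylate (racemic, mixture of diastereomers) | CCCCCCCC1CC(Cl)=CC(=O)C1C(=O)OCc1ccccc1
A5 | alternative 2 | benzyl 6-heptyl-2-hydroxy-4-methoxybenzoate | CCCCCCCc1cc(OC)cc(O)c1C(=O)OCc1ccccc1
A6 | alternative 2 | benzyl 4-{2-[(benzyloxy)carbonyl]-3-heptyl-5-methoxyphenoxy}-6-heptyl-2-oxocyclohex-3-ene-1-carboxylate (racemic, mixture of diastereomers) | CCCCCCCC1CC(Oc2cc(OC)cc(CCCCCCC)c2C(=O)OCc2ccccc2)=CC(=O)C1C(=O)OCc1ccccc1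
A7 | alternative 3 | 2-heptyl-4-methoxy-6-(trimethylsilyl)phenyl trifluoromethanesulfonate | CCCCCCCc1cc(OC)cc([Si](C)(C)C)c1OS(=O)(=O)C(F)(F)F
A8 | alternative 3 | 3-heptyl-5-methoxy-1,2-didehydrobenzene (aryne) | CCCCCCCC1=CC(OC)=CC#C1
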